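**Retrosynthetic overview**

1. Rings and locants: A = dihydropyran; B = cyclohexane (C1 = quaternary carbon with the ether oxygen and the lactone carbonyl, C2 = CH–O, C3 = CH2, C4 = ring-fusion carbon with the lactone oxygen, C5 = ring-fusion CH, C6 = CH joined to ring A); C = cyclopentane (C4, C5, CH2, CH–O, CH2); lactone bridge C1–C(=O)–O–C4.
2. Ring A is closed last by a divalent-palladium-catalysed syn-SN2′ etherification of dienyl alcohol 22, which comes from Suzuki–Miyaura coupling of (Z)-vinyl iodide 15 with the octanal-derived boronate 20.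
3. Rings B and C and the lactone bridge are made in one operation (10 → 11): SnCl4-chelated Prins closure of ring B (C1–C6 bond), shift of one cyclobutane CH2 from C4 to C5 (four-membered ring → ring C), and capture of the C4 cation by the C1 ester.
4. Feature that allows it: C4 is a tertiary, oxygen-bearing ring-fusion carbon (a cation site) lying 1,4 across ring B from the carboxyl-bearing C1 and 1,3 to the carbinol carbon of ring C, so ring C is C5 plus a 3-oxygenated cyclobutane spiro at C4.
5. Keto ester 10 comes from 3-(benzyloxy)cyclobutanone 1 by olefination, vinyl conjugate addition, cross-metathesis, two-carbon homologation and asymmetric epoxidation/benzyl alcohol opening (sets C2, which relays the other core stereocentres); ring order: cyclobutane (bought) → B + C + lactone → A.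

Key step: step 9

Remark (assumption): the tert-butyl enoate 7 is taken to be accepted by the yttrium epoxidation catalyst, and the ligand enantiomer used is the one that delivers the (2R,3S)-epoxide.

**Route**

Step 1
Reactants: 1 3-(benzyloxy)cyclobutan-1-one
Product: 2 ethyl 2-[3-(benzyloxy)cyclobutylidene]acetate (racemic)
Conditions: (EtO)2P(O)CH2CO2Et, NaH, THF, 0 °C → rt
Reagents that add atoms: triethyl phosphonoacetate, CCOC(=O)CP(=O)(OCC)OCC
Why: Horner–Wadsworth–Emmons olefination of the strained and therefore reactive cyclobutanone; no stereocentre results, because the axial chirality of racemic 2 is removed in step 2.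

Step 2
Reactants: 2 ethyl 2-[3-(benzyloxy)cyclobutylidene]acetate
Product: 4 ethyl 2-[3-(benzyloxy)-1-ethenylcyclobutyl]acetate (benzyloxy cis to the acetate arm), via silyl ketene acetal 3 (not isolated)
Conditions: CH2=CHMgBr, CuI (20 mol %), Me3SiCl, THF, −78 → −20 °C; then 1 M HCl
Reagents that add atoms: vinylmagnesium bromide, C=C[Mg]Br; chlorotrimethylsilane, C[Si](C)(C)Cl (its silyl group is carried by 3 only)
Why: Copper-catalysed, chlorotrimethylsilane-accelerated conjugate addition to a cyclobutylidene ester, driven by relief of strain at the ring sp2 carbon; the vinyl group should enter anti to the 3-benzyloxy group (the facial preference of nucleophilic additions to 3-substituted cyclobutanones), so the benzyloxy group ends cis to the acetate arm, and ketene acetal 3 is hydrolysed on acidic work-up.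

Step 3
Reactants: 4 ethyl 2-[3-(benzyloxy)-1-ethenylcyclobutyl]acetate
Product: 5 ethyl 2-{3-(benzyloxy)-1-[(E)-3-(benzyloxy)prop-1-enyl]cyclobutyl}acetate
Conditions: (Z)-BnOCH2CH=CHCH2OBn (3 equiv), second-generation Hoveyda–Grubbs catalyst (5 mol %), CH2Cl2, 40 °C
Reagents that add atoms: (Z)-1,4-bis(benzyloxy)but-2-ene, C(/C=C\COCc1ccccc1)OCc1ccccc1
Why: Olefin cross-metathesis: the hindered vinyl group on the quaternary carbon does not homodimerise and should be crossed with the excess symmetrical allylic ether to give the thermodynamically preferred E alkene.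

Step 4
Reactants: 5 ethyl 2-{3-(benzyloxy)-1-[(E)-3-(benzyloxy)prop-1-enyl]cyclobutyl}acetate
Product: 6 2-{3-(benzyloxy)-1-[(E)-3-(benzyloxy)prop-1-enyl]cyclobutyl}acetaldehyde
Conditions: i-Bu2AlH (1.1 equiv), CH2Cl2, −78 °C; aq. Rochelle salt
Reagents that add atoms: none
Why: Partial reduction of the ester with i-Bu2AlH through the tetrahedral aluminium hemiacetal, which releases the aldehyde only on work-up; no stereocentre is touched.

Step 5
Reactants: 6 2-{3-(benzyloxy)-1-[(E)-3-(benzyloxy)prop-1-enyl]cyclobutyl}acetaldehyde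
Product: 7 tert-butyl (E)-4-{3-(benzyloxy)-1-[(E)-3-(benzyloxy)prop-1-enyl]cyclobutyl}but-2-enoate
Conditions: Ph3P=CHCO2t-Bu, CH2Cl2, rt
Reagents that add atoms: tert-butyl (triphenylphosphoranylidene)acetate, CC(C)(C)OC(=O)C=P(c1ccccc1)(c1ccccc1)c1ccccc1
Why: Wittig olefination with a stabilised ylide, which should give the (E)-enoate.

Step 6
Reactants: 7 tert-butyl (E)-4-{3-(benzyloxy)-1-[(E)-3-(benzyloxy)prop-1-enyl]cyclobutyl}but-2-enoate
Product: 8 tert-butyl (2R,3S)-3-({3-(benzyloxy)-1-[(E)-3-(benzyloxy)prop-1-enyl]cyclobutyl}methyl)oxirane-2-carboxylate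
Conditions: Y(OiPr)3 (5 mol %), ether-linked biphenyl-2,2′-diol ligand (5 mol %, enantiomer for the 2R,3S sense), Ph3As=O (5 mol %), t-BuOOH, 4 Å molecular sieves, THF, rt
Reagents that add atoms: tert-butyl hydroperoxide, CC(C)(C)OO
Why: Catalytic asymmetric nucleophilic (Weitz–Scheffer-type) epoxidation of an α,β-unsaturated ester by a chiral yttrium peroxide: peroxide conjugate addition touches only the electron-poor alkene, and the ligand sets both epoxide carbons (trans, from the E alkene).

Step 7
Reactants: 8 tert-butyl (2R,3S)-3-({3-(benzyloxy)-1-[(E)-3-(benzyloxy)prop-1-enyl]cyclobutyl}methyl)oxirane-2-carboxylate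
Product: 9 tert-butyl (2R,3R)-3-(benzyloxy)-4-{3-(benzyloxy)-1-[(E)-3-(benzyloxy)prop-1-enyl]cyclobutyl}-2-hydroxybutanoate
Conditions: BnOH (4 equiv), BF3·OEt2 (20 mol %), CH2Cl2, −20 °C
Reagents that add atoms: benzyl alcohol, OCc1ccccc1
Why: Lewis-acid-catalysed alcoholysis of a 2,3-epoxy ester, which should open at C3 (remote from the destabilising ester) with inversion and so install the (3R) benzyl ether that later chelates.

Step 8
Reactants: 9 tert-butyl (2R,3R)-3-(benzyloxy)-4-{3-(benzyloxy)-1-[(E)-3-(benzyloxy)prop-1-enyl]cyclobutyl}-2-hydroxybutanoate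
Product: 10 tert-butyl (3R)-3-(benzyloxy)-4-{3-(benzyloxy)-1-[(E)-3-(benzyloxy)prop-1-enyl]cyclobutyl}-2-oxobutanoate
Conditions: Dess–Martin periodinane, CH2Cl2, 0 °C → rt; used crude
Reagents that add atoms: none
Why: Dess–Martin oxidation of the α-hydroxy ester to the α-keto ester under neutral conditions that should not epimerise the enolisable benzyloxy-bearing carbon.

Step 9
Reactants: 10 tert-butyl (3R)-3-(benzyloxy)-4-{3-(benzyloxy)-1-[(E)-3-(benzyloxy)prop-1-enyl]cyclobutyl}-2-oxobutanoate
Product: 11 tricyclic hydroxy lactone (rings B and C with the C1→C4 lactone bridge; C1-OH; benzyl ethers at C2 and at the ring-C carbinol; CH2OBn arm on C6)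
Conditions: SnCl4 (1.5 equiv), CH2Cl2, −78 → −40 °C; then aq. NaHCO3
Reagents that add atoms: none
Why: Proposed new method: SnCl4 binds the ketone oxygen together with the neighbouring benzyloxy oxygen of 10 and the (E)-alkene attacks the activated carbonyl carbon through a chair (6-endo-trig closure of ring B); the cyclobutane C–C bond anti-periplanar to the new bond then shifts to the electron-deficient carbon (ring C is closed by a four-to-five ring expansion, a Wagner–Meerwein shift releasing about 20 kcal/mol of strain), and the tertiary cation left at C4 is captured across ring B by the carbonyl oxygen of the axial tert-butyl ester, which loses 2-methylpropene (six-membered lactone bridge). The closest known reaction types are the Lewis-acid Prins (carbonyl-ene) cyclisation of unsaturated α-keto esters, the Prins–pinacol ring-enlarging annulation of alkenylcyclobutanols and cation capture by tert-butyl esters; a cyclobutane without the pinacol hydroxyl and with an ester terminator has not been used in this way. C1 is set by the five-membered chelate (new hydroxyl cis to the C2 benzyloxy group, ester axial), C6 by the E geometry of the alkene (arm equatorial in the chair), C5 by anti addition across the alkene (the migrating CH2 enters trans to the new C1–C6 bond), and C4 by the need of the ester to bridge from its own face, anti to the CH2 that has left. The step needs 6-endo instead of 5-exo attack, secured by cyclobutylcarbinyl stabilisation of the developing charge and by the inductively withdrawing benzyloxymethyl group on the other alkene carbon, and it needs the shift to outrun proton loss or chloride capture, secured by strain release and the low temperature. If the axial ester traps the first cation, the γ-lactone so formed has its C–O bond anti to the same cyclobutane bond and should funnel to 11 under the Lewis acid.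

Step 10
Reactants: 11 tricyclic hydroxy lactone tris(benzyl ether)
Product: 12 tricyclic tetraol lactone (C1-OH, C2-OH, ring-C OH, CH2OH on C6)
Conditions: H2 (1 atm), Pd/C, EtOAc/MeOH, rt
Reagents that add atoms: none
Why: Hydrogenolysis of the three benzyl ethers over palladium on carbon at a stage where no alkene is present; lactone and tertiary alcohol are inert.

Step 11
Reactants: 12 tricyclic tetraol lactone
Product: 13 tetrakis(triethylsilyl) ether of 12
Conditions: Et3SiOTf (6 equiv), 2,6-lutidine, CH2Cl2, −78 → 0 °C
Reagents that add atoms: triethylsilyl trifluoromethanesulfonate, CC[Si](CC)(CC)OS(=O)(=O)C(F)(F)F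
Why: Exhaustive silylation with the silyl triflate protects all four hydroxyls, including the tertiary C1 hydroxyl, whose free alkoxide could otherwise open the later β-hydroxy aldehyde by retro-aldol cleavage.

Step 12
Reactants: 13 tetrakis(triethylsilyl) ether
Product: 14 C6-carbaldehyde with triethylsilyl ethers at C1, C2 and the ring-C carbinol
Conditions: (COCl)2, DMSO, CH2Cl2, −78 → −30 °C; then Et3N, → 0 °C
Reagents that add atoms: none
Why: Swern oxidation applied directly to the per-silylated polyol: the chlorosulfonium reagent cleaves only the unhindered primary triethylsilyl ether and oxidises that position to the aldehyde, while the secondary and tertiary silyl ethers survive.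

Step 13
Reactants: 14 C6-carbaldehyde tris(triethylsilyl ether)
Product: 15 (Z)-2-iodoprop-1-enyl compound (cage residue cis to iodine)
Conditions: Ph3PEtI, n-BuLi, THF, 0 °C; I2, −78 °C; NaN(SiMe3)2, −20 °C; then 14, −78 → −20 °C
Reagents that add atoms: ethyltriphenylphosphonium iodide, CC[P+](c1ccccc1)(c1ccccc1)c1ccccc1.[I-]; iodine, II
Why: Stork–Zhao olefination: the α-iodo ylide adds under kinetic control to give the (Z)-2-iodoalkene, and C6 should keep its configuration because the arm already occupies the less hindered position facing the lactone bridge.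

Step 14
Reactants: 16 octanal
Product: 17 rac-dec-1-yn-3-ol
Conditions: HC≡CMgBr, THF, 0 °C; then 1 M HCl
Reagents that add atoms: ethynylmagnesium bromide, C#C[Mg]Br
Why: Grignard addition of the acetylide to the aldehyde gives the racemic propargylic alcohol.

Step 15
Reactants: 17 rac-dec-1-yn-3-ol
Product: 18 dec-1-yn-3-one
Conditions: Dess–Martin periodinane, CH2Cl2, rt
Reagents that add atoms: none
Why: Dess–Martin oxidation to the ynone removes the stereocentre so that it can be reset by reagent control.

Step 16
Reactants: 18 dec-1-yn-3-one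
Product: 19 (R)-dec-1-yn-3-ol
Conditions: (R)-Alpine-Borane (B-isopinocampheyl-9-borabicyclo[3.3.1]nonane from (+)-α-pinene), THF, rt; then ethanolamine
Reagents that add atoms: none
Why: Midland reduction: the chiral trialkylborane transfers its β-hydride to the ynone in a boat-like six-membered transition state with the small ethynyl group next to the pinane methyl, and the reagent from (+)-α-pinene should give the (R)-1-alkyn-3-ol.

Step 17
Reactants: 19 (R)-dec-1-yn-3-ol
Product: 20 (R,E)-1-(4,4,5,5-tetramethyl-1,3,2-dioxaborolan-2-yl)dec-1-en-3-ol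
Conditions: B2pin2, CuCl (5 mol %), Xantphos (5 mol %), NaOt-Bu (10 mol %), MeOH, THF, rt
Reagents that add atoms: bis(pinacolato)diboron, CC1(C)OB(OC1(C)C)B1OC(C)(C)C(C)(C)O1
Why: Copper-catalysed formal hydroboration (syn borylcupration with boron at the terminal carbon, then protonation by methanol) should give the (E)-alkenyl boronate and leave the free carbinol untouched.

Step 18
Reactants: 15 (Z)-vinyl iodide; 20 (R,E)-alkenyl boronate
Product: 21 (Z,E)-dienyl (R)-carbinol with triethylsilyl ethers at C1, C2 and the ring-C carbinol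
Conditions: Pd(dppf)Cl2 (5 mol %), Ph3As (20 mol %), Cs2CO3, DMF/THF/H2O, rt
Reagents that add atoms: none
Why: Suzuki–Miyaura coupling, which proceeds with retention of both alkene geometries and so fixes the (Z,E)-diene; the mild base at room temperature should spare lactone and silyl ethers.

Step 19
Reactants: 21 (Z,E)-dienyl carbinol tris(triethylsilyl ether)
Product: 22 (Z,E)-dienyl carbinol tetraol
Conditions: HF·pyridine, pyridine, THF, 0 °C → rt
Reagents that add atoms: none
Why: Fluoride-driven cleavage of the three triethylsilyl ethers under pyridine-buffered conditions that should not ionise the dienyl carbinol.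

Step 20
Reactants: 22 (Z,E)-dienyl carbinol tetraol
Product: 23 CNP0127096.2 (target)
Conditions: PdCl2(MeCN)2 (10 mol %), THF, 0 °C
Reagents that add atoms: none
Why: Divalent-palladium-catalysed intramolecular syn-SN2′ etherification of a hydroxy dienyl alcohol with 1,3-chirality transfer: the tertiary C1 hydroxyl adds 6-exo to the alkene face syn to the departing (R)-carbinol hydroxyl in the conformer whose carbinol C–H eclipses the alkene, which closes ring A, sets the ring-A ether carbon and leaves the (E)-nonenyl alkene, while the two secondary hydroxyls cannot reach the diene across the cage.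

**Compound list**

1 | 3-(benzyloxy)cyclobutan-1-one | O=C1CC(OCc2ccccc2)C1 | starting material
2 | ethyl 2-[3-(benzyloxy)cyclobutylidene]acetate (racemic) | CCOC(=O)C=C1CC(OCc2ccccc2)C1 | intermediate
3 | trimethylsilyl ketene acetal of 4 (not isolated) | CCOC(O[Si](C)(C)C)=C[C@]1(C=C)C[C@H](OCc2ccccc2)C1 | intermediate
4 | ethyl 2-[3-(benzyloxy)-1-ethenylcyclobutyl]acetate, benzyloxy cis to the acetate arm | CCOC(=O)C[C@]1(C=C)C[C@H](OCc2ccccc2)C1 | intermediate
5 | ethyl 2-{3-(benzyloxy)-1-[(E)-3-(benzyloxy)prop-1-enyl]cyclobutyl}acetate, same relative configuration | CCOC(=O)C[C@]1(/C=C/COCc2ccccc2)C[C@H](OCc2ccccc2)C1 | intermediate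
6 | 2-{3-(benzyloxy)-1-[(E)-3-(benzyloxy)prop-1-enyl]cyclobutyl}acetaldehyde | O=CC[C@]1(/C=C/COCc2ccccc2)C[C@H](OCc2ccccc2)C1 | intermediate
7 | tert-butyl (E)-4-{3-(benzyloxy)-1-[(E)-3-(benzyloxy)prop-1-enyl]cyclobutyl}but-2-enoate | CC(C)(C)OC(=O)/C=C/C[C@]1(/C=C/COCc2ccccc2)C[C@H](OCc2ccccc2)C1 | intermediate
8 | tert-butyl (2R,3S)-3-({3-(benzyloxy)-1-[(E)-3-(benzyloxy)prop-1-enyl]cyclobutyl}methyl)oxirane-2-carboxylate | CC(C)(C)OC(=O)[C@@H]1O[C@H]1C[C@]2(/C=C/COCc3ccccc3)C[C@H](OCc3ccccc3)C2 | intermediate
9 | tert-butyl (2R,3R)-3-(benzyloxy)-4-{3-(benzyloxy)-1-[(E)-3-(benzyloxy)prop-1-enyl]cyclobutyl}-2-hydroxybutanoate | CC(C)(C)OC(=O)[C@H](O)[C@H](OCc1ccccc1)C[C@]2(/C=C/COCc1ccccc1)C[C@H](OCc1ccccc1)C2 | intermediate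
10 | tert-butyl (3R)-3-(benzyloxy)-4-{3-(benzyloxy)-1-[(E)-3-(benzyloxy)prop-1-enyl]cyclobutyl}-2-oxobutanoate | CC(C)(C)OC(=O)C(=O)[C@H](OCc1ccccc1)C[C@]2(/C=C/COCc1ccccc1)C[C@H](OCc1ccccc1)C2 | intermediate
11 | tricyclic hydroxy lactone: C1-OH, C2-OBn, ring-C OBn, CH2OBn on C6 | O[C@@]12C(=O)O[C@]3(C[C@H](OCc4ccccc4)C[C@@H]3[C@H]1COCc4ccccc4)C[C@H]2OCc4ccccc4 | intermediate
12 | tricyclic tetraol lactone | O[C@@]12C(=O)O[C@]3(C[C@H](O)C[C@@H]3[C@H]1CO)C[C@H]2O | intermediate
13 | tetrakis(triethylsilyl) ether of 12 | CC[Si](CC)(CC)O[C@@]12C(=O)O[C@]3(C[C@H](O[Si](CC)(CC)CC)C[C@@H]3[C@H]1CO[Si](CC)(CC)CC)C[C@H]2O[Si](CC)(CC)CC | intermediate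
14 | C6-carbaldehyde, tris(triethylsilyl ether) | CC[Si](CC)(CC)O[C@@]12C(=O)O[C@]3(C[C@H](O[Si](CC)(CC)CC)C[C@@H]3[C@H]1C=O)C[C@H]2O[Si](CC)(CC)CC | intermediate
15 | C6-[(Z)-2-iodoprop-1-enyl] compound, tris(triethylsilyl ether) | CC[Si](CC)(CC)O[C@@]12C(=O)O[C@]3(C[C@H](O[Si](CC)(CC)CC)C[C@@H]3[C@H]1/C=C(\I)C)C[C@H]2O[Si](CC)(CC)CC | intermediate
16 | octanal | CCCCCCCC=O | starting material
17 | rac-dec-1-yn-3-ol | CCCCCCCC(O)C#C | intermediate
18 | dec-1-yn-3-one | CCCCCCCC(=O)C#C | intermediate
19 | (R)-dec-1-yn-3-ol | CCCCCCC[C@@H](O)C#C | intermediate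
20 | (R,E)-1-(4,4,5,5-tetramethyl-1,3,2-dioxaborolan-2-yl)dec-1-en-3-ol | CCCCCCC[C@@H](O)/C=C/B1OC(C)(C)C(C)(C)O1 | intermediate
21 | C6-[(1Z,3E,5R)-5-hydroxy-2-methyldodeca-1,3-dienyl] compound, tris(triethylsilyl ether) | CC[Si](CC)(CC)O[C@@]12C(=O)O[C@]3(C[C@H](O[Si](CC)(CC)CC)C[C@@H]3[C@H]1/C=C(\C=C\[C@H](O)CCCCCCC)C)C[C@H]2O[Si](CC)(CC)CC | intermediate
22 | C6-[(1Z,3E,5R)-5-hydroxy-2-methyldodeca-1,3-dienyl] tetraol lactone | O[C@@]12C(=O)O[C@]3(C[C@H](O)C[C@@H]3[C@H]1/C=C(\C=C\[C@H](O)CCCCCCC)C)C[C@H]2O | intermediate
23 | CNP0127096.2 | CCCCCCC/C=C/[C@H]1O[C@@]23C(=O)O[C@]4(C[C@H](O)C[C@@H]4[C@H]2C=C1C)C[C@H]3O | target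

**Count**

Total step count: 20. Longest linear sequence: 16 steps (steps 1–13 and 18–20); steps 14–17 make the side-chain fragment.

**Steps most likely to fail**

Step 9 (Proposed new method). The first-formed cation may be quenched (ester capture at C5, chloride capture or proton loss) before the cyclobutane bond migrates, or attack may go 5-exo. The fallback runs the two events separately with known reaction types and sets out from 10. TiCl4 (1.1 equiv) in CH2Cl2 at −90 °C with a cold quench should stop at the Prins cyclisation–lactonisation product, the spiro γ-lactone F1 (the axial ester traps the cation at C5 and 2-methylpropene is lost). F1 is then treated with catalytic CF3SO3H in (CF3)2CHOH/CH2Cl2 at 0 °C: alkyl–oxygen ionisation at C5 with migration of the anti-periplanar cyclobutane bond (the solvolytic Wagner–Meerwein ring expansion of a cyclobutylcarbinyl ester) and recapture at C4 should give 11, where the route is rejoined.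

Step 20. Chirality transfer may be lost through acid-type ionisation of the dienyl carbinol, or the hindered tertiary hydroxyl may attack too slowly. The fallback sets out from 15. Nozaki–Hiyama–Kishi coupling with (E)-dec-2-enal (CrCl2, NiCl2 1 mol %, DMSO, rt) should give the bis-allylic alcohol F4 as a mixture of carbinol epimers, and HF·pyridine then removes the silyl groups to give the tetraol F5. A trace of camphorsulfonic acid in CH2Cl2 should ionise the doubly allylic carbinol to a pentadienyl cation, which the C1 hydroxyl captures in a six-membered closure under equilibrating conditions; the route comes back at 23 after removal of the epimer at the ether carbon should it form.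

Step 13. Addition of the bulky α-iodo ylide to the hindered aldehyde may be slow, with competing epimerisation at the aldehyde α-carbon and decay of the ylide. The fallback sets out from 14. Ramirez olefination (CBr4, PPh3, CH2Cl2, 0 °C) should give the 1,1-dibromoalkene F2. A trans-selective Negishi mono-methylation (Me2Zn, Pd(DPEphos)Cl2 cat., THF) replaces the bromine trans to the cage and should give the (Z)-vinyl bromide F3. F3 enters the Suzuki–Miyaura coupling with 20 under the conditions of step 18 and comes back at 21.

**Further compounds**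

F1 | step 9 | spiro γ-lactone (C1 carboxyl bound to the C5 oxygen; 3-benzyloxycyclobutane still spiro at C4) | O[C@@]12C(=O)O[C@@H]([C@H]1COCc3ccccc3)[C@]4(C[C@H](OCc3ccccc3)C4)C[C@H]2OCc3ccccc3
F2 | step 13 | C6-(2,2-dibromoethenyl) compound, tris(triethylsilyl ether) | CC[Si](CC)(CC)O[C@@]12C(=O)O[C@]3(C[C@H](O[Si](CC)(CC)CC)C[C@@H]3[C@H]1C=C(Br)Br)C[C@H]2O[Si](CC)(CC)CC
F3 | step 13 | C6-[(Z)-2-bromoprop-1-enyl] compound, tris(triethylsilyl ether) | CC[Si](CC)(CC)O[C@@]12C(=O)O[C@]3(C[C@H](O[Si](CC)(CC)CC)C[C@@H]3[C@H]1/C=C(\Br)C)C[C@H]2O[Si](CC)(CC)CC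
F4 | step 20 | C6-[(1Z,4E)-3-hydroxy-2-methyldodeca-1,4-dienyl] compound, tris(triethylsilyl ether), both carbinol epimers | CC[Si](CC)(CC)O[C@@]12C(=O)O[C@]3(C[C@H](O[Si](CC)(CC)CC)C[C@@H]3[C@H]1/C=C(\C(O)/C=C/CCCCCCC)C)C[C@H]2O[Si](CC)(CC)CC
F5 | step 20 | C6-[(1Z,4E)-3-hydroxy-2-methyldodeca-1,4-dienyl] tetraol lactone, both carbinol epimers | O[C@@]12C(=O)O[C@]3(C[C@H](O)C[C@@H]3[C@H]1/C=C(\C(O)/C=C/CCCCCCC)C)C[C@H]2O
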